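- In a stirred vessel of constant volume, initiator and free monomer go in by the recipes below, and you want the monomer in chains at the end of elm and of ash.

| setting | amber | violet | elm | ash |
|---|---|---|---|---|
| free monomer | 10 mM (in portions, 4) | 10 mM (in portions, 4) | 10 mM (in portions, 4) | 10 mM |
| initiator | 17 µM | 51 µM | 71 µM | 25 µM |
| remark | run made earlier; portions every 1.5 h | run made earlier; portions every 1.5 h | the portions of free monomer follow each other after 1.5 h, the first at the start | everything together at the start |
| time |  |  | 15 h | 8.0 h |

| run | time / h | monomer in chains / % | free monomer / % |
|---|---|---|---|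
| amber | 0.667 | 0.5 | 23.6 |
| amber | 2.00 | 0 | 49.5 |
| amber | 4.00 | 2.9 | 73.5 |
| amber | 6.00 | 7.6 | 92.3 |
| amber | 8.00 | 14.5 | 85.6 |
| amber | 10.0 | 21.3 | 79.6 |
| violet | 2.00 | 0 | 46.8 |
| violet | 4.00 | 5.8 | 69.5 |
| violet | 5.00 | 12.7 | 85.8 |
| violet | 8.00 | 34.4 | 64.1 |
| violet | 10.0 | 45.7 | 49.9 |

(readings scatter by 1 percentage point)

- a reading or a percentage of monomer in chains counts all its forms, free or not

- the flask that ends with the higher amount of monomer in chains, in percent of the free monomer charged, or "neither" when 2 percentage points or less lies between them (elm / ash / neither)
- final monomer in chains, as a percentage of the free monomer charged, in elm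
- final monomer in chains, as a percentage of the free monomer charged, in ash

- Late in both runs, with the portions in, free monomer falls by a steady factor per hour, a pseudo-first-order fall: 0.0363 h⁻¹ in amber and 0.125 h⁻¹ in violet, read through the scatter.
- Those constants stand 3.44 to one, the initiator charges 3.00 to one, so I divide by the charge and carry the mean, the growth constant per initiator charged: 38.3 M⁻¹ min⁻¹.
- Chains extrapolate back to zero at 2.77 h in amber and 3.16 h in violet; through readings good to 1 percentage point I can't tell whether the knee shifts with initiator, so I take 2.96 h for both.
- In the dosed runs that knee costs 1.11 h of whole charge in the vessel, which ash, charged at once, pays in that same time; after this flat start my ash falls at 0.0574 h⁻¹ and ends with 32.7% in chains.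
- Elm, dosed like the runs, turns at the same knee and falls at 0.163 h⁻¹; its last portion lifts free monomer to a peak of 83.4% at 4.50 h.
- My elm curve crosses its chains at 7.64 h. No reading after the last portion shows a level, violet's free monomer still falling to 49.9% at its last reading, so I draw none, and my elm ends with 84.9% in chains.
- The forecast, with numbers other than mine, says elm, 82% for elm and 28% for ash, on “slow activation of the initiator”.
- The flasks give elm: elm 77.4%, less than my figure, and ash 29.5%, also less.

    free monomer + initiator → living end + monomer in chains (k = 0.810 M⁻¹ min⁻¹)
    free monomer + living end → monomer in chains + living end, rate k2*[living end]*[free monomer] (k = 44.0 M⁻¹ min⁻¹)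
    monomer in chains → over-reaction product (k = 3.00 × 10⁻⁶ min⁻¹)
    monomer in chains + living end → free monomer + living end, rate k4*[living end] as long as [monomer in chains] is above zero (k = 0.0380 min⁻¹)
    initiator + monomer in chains ⇌ idle complex, settled at all times (K = 39.0 M⁻¹)

- Turn ash's end around: its 71% of free monomer, with the carried constant, means 6.09 h of running time, shorter than the 6.89 h I allowed. Keep that running time for a neighbour of ash, charged with 0.042 mM of initiator and read after the same hours. The constant times that charge times those hours leaves 55.6% free. The neighbour holds 56.5% free monomer and 43.4% in chains.

The data come from a simulation for substances that don't exist; noise was put on by code.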